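The cyclohexane ring atoms are labelled C1 (ketone), C2 (methyl-bearing epoxide carbon), C3 (epoxide CH), C4 (CH2), C5 (side-chain CH) and C6 (acyloxy CH). The route rests on a catalytic asymmetric Diels–Alder reaction that builds this ring from 3-methylfuran and an acrylimide. It exploits the 1,4-relation of the oxygen-bearing carbons C3 and C6: they are the furan α-carbons, C2 carries the furan methyl, and C4–C5 is the dienophile. One operation forms C3–C4 and C5–C6, sets C5 and C6, and parks the C6 oxygen in a bridge whose later β-elimination gives the enone. The side chain grows from the acyl group through an enol triflate; the hydroperoxide comes last by a singlet-oxygen ene reaction.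

Key step: step 1

Remark on labels: in the side chain, C7 is the alkene carbon on C5, C14 its CH2, C8 the ketone, C9 and C10 the next two carbons, and C11 the hydroperoxide carbon.

Assumption: the copper complex of the (R,R)-ligand is taken to give the (2R)-endo adduct, the mirror image of the (2S)-endo sense usual for the (S,S)-ligand with acrylimide dienophiles.

Step 1
Reactants: 1 3-methylfuran; 2 3-(prop-2-enoyl)-1,3-oxazolidin-2-one
Product: 3 3-{[(1R,2R,4R)-5-methyl-7-oxabicyclo[2.2.1]hept-5-en-2-yl]carbonyl}-1,3-oxazolidin-2-one (endo adduct)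
Conditions: Cu(SbF6)2 and (4R,4'R)-2,2'-(propane-2,2-diyl)bis(4-tert-butyl-4,5-dihydro-1,3-oxazole) (10 mol % each), excess 1, CH2Cl2, −78 °C
Reagents that add atoms: none
Why: Lewis-acid-catalysed normal-demand [4+2] cycloaddition in which the acrylimide is held as a two-point chelate on square-planar divalent copper, one face of its s-cis enoyl unit is blocked by a tert-butyl group of the ligand, and the furan adds in a concerted, asynchronous way. The closest known reaction type is the copper bis(oxazoline)-catalysed Diels–Alder reaction of acryloyl oxazolidinones with furan and cyclopentadiene. The step closes the cyclohexene ring (and with it the oxolane ring of the 7-oxanorbornene) by suprafacial [4+2] cycloaddition, forming C3–C4 and C5–C6 and leaving the furan oxygen as a bridge between C3 and C6. C3 and C6 are fixed by the suprafacial addition, C5 is set relative to C6 by the endo transition state (acyl group anti to the oxygen bridge, the later trans C5/C6 relation), and the absolute sense is set by the ligand. The step needs regioselectivity, which should come from the furan α-carbon next to the methyl group being the more nucleophilic terminus and bonding to the β-carbon (C4) of the chelated acrylimide. It also needs kinetic control, because warming allows cycloreversion and drift to the exo isomer, hence the low temperature and prompt conversion of 3.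

Step 2
Reactants: 3 endo imide adduct
Product: 4 (1R,2R,4R)-N-methoxy-N,5-dimethyl-7-oxabicyclo[2.2.1]hept-5-ene-2-carboxamide
Conditions: Me(MeO)NH·HCl, AlMe3, CH2Cl2, 0 °C to rt
Reagents that add atoms: N,O-dimethylhydroxylamine hydrochloride, CNOC.Cl
Why: Aluminium amide transamination (Weinreb amide formation) should attack the more electrophilic exocyclic imide carbonyl and expel the oxazolidinone without epimerising C5, whose amide α-proton is only weakly acidic.

Step 3
Reactants: 4 Weinreb amide
Product: 5 1-[(1R,2R,4R)-5-methyl-7-oxabicyclo[2.2.1]hept-5-en-2-yl]ethan-1-one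
Conditions: MeMgBr, THF, −78 to 0 °C; cold NH4Cl work-up
Reagents that add atoms: methylmagnesium bromide, C[Mg]Br
Why: Grignard addition to a Weinreb amide stops at the chelated tetrahedral intermediate, so the methyl ketone appears only on work-up and over-addition is avoided; the cold, weakly acidic work-up should keep the endo ketone from epimerising at C5.

Step 4
Reactants: 5 methyl ketone
Product: 7 1-[(1R,2R,4R)-5-methyl-7-oxabicyclo[2.2.1]hept-5-en-2-yl]ethenyl trifluoromethanesulfonate, via potassium enolate 6 (not isolated)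
Conditions: KN(SiMe3)2, THF, −78 °C; then PhNTf2, −78 to 0 °C
Reagents that add atoms: N-phenylbis(trifluoromethanesulfonimide), O=S(=O)(N(c1ccccc1)S(=O)(=O)C(F)(F)F)C(F)(F)F
Why: Kinetic deprotonation with the hindered amide base should take the methyl group and not the C5 methine, and O-triflation of the enolate gives the enol triflate, which makes C5 non-enolisable and stores C7 as a vinyl electrophile.

Step 5
Reactants: 7 enol triflate
Product: 9 1-[(1S,2R,4R,5R,6R)-6-hydroxy-5-methyl-7-oxabicyclo[2.2.1]heptan-2-yl]ethenyl trifluoromethanesulfonate (exo alcohol), via exo-alkylborane 8 (not isolated)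
Conditions: BH3·THF, THF, 0 °C; then NaBO3·4H2O, H2O, rt
Reagents that add atoms: sodium perborate tetrahydrate (NaBO3·4H2O, drawn as the peroxoborate salt), [Na+].[Na+].O[B-]1(O)OO[B-](O)(O)OO1
Why: Brown hydroboration–oxidation: the electrophilic borane should add to the strained, electron-rich trisubstituted ring alkene and not to the electron-poor enol triflate, from the exo face with boron on the less substituted carbon C1, and perborate oxidises the C–B bond with retention.

Step 6
Reactants: 9 exo alcohol
Product: 12 (1S,6R)-3-methyl-2-oxo-6-{1-[(trifluoromethanesulfonyl)oxy]ethenyl}cyclohex-3-en-1-yl 3-methylbutanoate, via oxanorbornanone 10 (not isolated), via hydroxy enone 11 (not isolated)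
Conditions: Dess–Martin periodinane, pyridine, CH2Cl2, 0 °C; then DBU, (i-PrCH2CO)2O, DMAP (cat.), 0 °C to rt
Reagents that add atoms: 3-methylbutanoic anhydride, CC(C)CC(=O)OC(=O)CC(C)C
Why: Dess–Martin oxidation gives the C1 ketone, whose only enolisable position is C2, so DBU should trigger a strain-driven E1cB β-elimination of the bridging oxygen from C3 to give the C2=C3 enone and the C6 alkoxide, which is acylated in situ; C5 and C6 are not touched, so the trans relation from the endo adduct is kept, and it is also the thermodynamically favoured one at the epimerisable C6.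

Step 7
Reactants: 12 acyloxy enone
Product: 13 (1S,2S,6R)-2-hydroxy-3-methyl-6-{1-[(trifluoromethanesulfonyl)oxy]ethenyl}cyclohex-3-en-1-yl 3-methylbutanoate
Conditions: NaBH4, CeCl3·7H2O, MeOH, −78 °C
Reagents that add atoms: none
Why: Luche reduction gives clean 1,2-reduction, and axial hydride attack on the half-chair with the C5 and C6 substituents equatorial should place the new C1 hydroxyl equatorial, cis to the C5 substituent and trans to the ester, as in the reduction of carvone to cis-carveol.

Step 8
Reactants: 13 allylic alcohol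
Product: 14 (1R,2R,3S,4R,6S)-2-hydroxy-1-methyl-4-{1-[(trifluoromethanesulfonyl)oxy]ethenyl}-7-oxabicyclo[4.1.0]heptan-3-yl 3-methylbutanoate
Conditions: VO(acac)2 (cat.), t-BuOOH, CH2Cl2, 0 °C to rt
Reagents that add atoms: tert-butyl hydroperoxide, CC(C)(C)OO
Why: Hydroxyl-directed epoxidation: the vanadium alkylperoxide bound to the allylic C1 hydroxyl delivers oxygen to the same face of the C2=C3 alkene, cis to the C5 substituent, which is the face a direct nucleophilic epoxidation of the enone would not give; the electron-poor enol triflate alkene should be inert.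

Step 9
Reactants: 15 4-methylpent-3-en-1-ol
Product: 16 4-methylpent-3-enal
Conditions: Dess–Martin periodinane, pyridine, CH2Cl2, 0 °C; used at once as a solution
Reagents that add atoms: none
Why: Dess–Martin oxidation of the primary homoallylic alcohol under buffered, non-basic conditions should give the β,γ-unsaturated aldehyde without moving the double bond into conjugation.

Step 10
Reactants: 14 epoxy alcohol enol triflate; 16 4-methylpent-3-enal
Product: 17 (1R,2R,3S,4S,6S)-2-hydroxy-4-(3-hydroxy-6-methylhepta-1,5-dien-2-yl)-1-methyl-7-oxabicyclo[4.1.0]heptan-3-yl 3-methylbutanoate (both epimers at the side-chain carbinol C8)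
Conditions: CrCl2, NiCl2 (cat.), DMF, rt
Reagents that add atoms: none
Why: Nozaki–Hiyama–Kishi coupling: nickel-catalysed activation of the enol triflate and transmetalation to chromium give an alkenylchromium species that should add chemoselectively to the aldehyde in the presence of the ester, the epoxide and the free hydroxyl; the C8 carbinol forms as a mixture, which does not matter because it is oxidised next.

Step 11
Reactants: 17 diol
Product: 18 (1S,3S,4S,6S)-1-methyl-4-(6-methyl-3-oxohepta-1,5-dien-2-yl)-2-oxo-7-oxabicyclo[4.1.0]heptan-3-yl 3-methylbutanoate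
Conditions: Dess–Martin periodinane (excess), pyridine, CH2Cl2, 0 °C
Reagents that add atoms: none
Why: Dess–Martin oxidation should convert both secondary alcohols in one operation, the epoxy alcohol to the epoxy ketone and the C8 alcohol to the cross-conjugated ketone, under buffered conditions that leave the epoxide, the ester and the skipped prenyl alkene in place.

Step 12
Reactants: 18 prenyl ketone
Product: 19 (1S,3S,4S,6S)-4-[(4E)-6-hydroperoxy-6-methyl-3-oxohepta-1,4-dien-2-yl]-1-methyl-2-oxo-7-oxabicyclo[4.1.0]heptan-3-yl 3-methylbutanoate (target)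
Conditions: O2, visible light, tetraphenylporphyrin (cat.), CH2Cl2, −20 °C
Reagents that add atoms: dioxygen, O=O
Why: Schenck ene reaction: singlet oxygen should react only with the electron-rich trisubstituted prenyl alkene, take a hydrogen from the carbonyl-activated C9 methylene and place the hydroperoxide on the tertiary C11, giving the conjugated (E)-γ-hydroperoxy enone as is usual for β,γ-unsaturated ketones.

Compound list
1 | 3-methylfuran | Cc1ccoc1 | starting material
2 | 3-(prop-2-enoyl)-1,3-oxazolidin-2-one | C=CC(=O)N1CCOC1=O | starting material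
3 | 3-{[(1R,2R,4R)-5-methyl-7-oxabicyclo[2.2.1]hept-5-en-2-yl]carbonyl}-1,3-oxazolidin-2-one (endo) | O=C(N3CCOC3=O)[C@@H]1C[C@H]2O[C@@H]1C=C2C | intermediate
4 | (1R,2R,4R)-N-methoxy-N,5-dimethyl-7-oxabicyclo[2.2.1]hept-5-ene-2-carboxamide | CON(C)C(=O)[C@@H]1C[C@H]2O[C@@H]1C=C2C | intermediate
5 | 1-[(1R,2R,4R)-5-methyl-7-oxabicyclo[2.2.1]hept-5-en-2-yl]ethan-1-one | CC(=O)[C@@H]1C[C@H]2O[C@@H]1C=C2C | intermediate
6 | potassium 1-[(1R,2R,4R)-5-methyl-7-oxabicyclo[2.2.1]hept-5-en-2-yl]ethen-1-olate | [K+].C=C([O-])[C@@H]1C[C@H]2O[C@@H]1C=C2C | intermediate (not isolated)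
7 | 1-[(1R,2R,4R)-5-methyl-7-oxabicyclo[2.2.1]hept-5-en-2-yl]ethenyl trifluoromethanesulfonate | C=C(OS(=O)(=O)C(F)(F)F)[C@@H]1C[C@H]2O[C@@H]1C=C2C | intermediate
8 | exo-alkylborane: as 9 with BH2 in place of the exo hydroxyl | C=C(OS(=O)(=O)C(F)(F)F)[C@@H]1C[C@H]2O[C@@H]1[C@H](B)[C@H]2C | intermediate (not isolated)
9 | 1-[(1S,2R,4R,5R,6R)-6-hydroxy-5-methyl-7-oxabicyclo[2.2.1]heptan-2-yl]ethenyl trifluoromethanesulfonate (exo OH, endo methyl) | C=C(OS(=O)(=O)C(F)(F)F)[C@@H]1C[C@H]2O[C@@H]1[C@H](O)[C@H]2C | intermediate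
10 | 1-[(1S,2R,4R,5S)-5-methyl-6-oxo-7-oxabicyclo[2.2.1]heptan-2-yl]ethenyl trifluoromethanesulfonate | C=C(OS(=O)(=O)C(F)(F)F)[C@@H]1C[C@H]2O[C@@H]1C(=O)[C@H]2C | intermediate (not isolated)
11 | 1-[(1R,6S)-6-hydroxy-4-methyl-5-oxocyclohex-3-en-1-yl]ethenyl trifluoromethanesulfonate | C=C(OS(=O)(=O)C(F)(F)F)[C@@H]1CC=C(C)C(=O)[C@H]1O | intermediate (not isolated)
12 | (1S,6R)-3-methyl-2-oxo-6-{1-[(trifluoromethanesulfonyl)oxy]ethenyl}cyclohex-3-en-1-yl 3-methylbutanoate | C=C(OS(=O)(=O)C(F)(F)F)[C@@H]1CC=C(C)C(=O)[C@H]1OC(=O)CC(C)C | intermediate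
13 | (1S,2S,6R)-2-hydroxy-3-methyl-6-{1-[(trifluoromethanesulfonyl)oxy]ethenyl}cyclohex-3-en-1-yl 3-methylbutanoate | C=C(OS(=O)(=O)C(F)(F)F)[C@@H]1CC=C(C)[C@H](O)[C@H]1OC(=O)CC(C)C | intermediate
14 | (1R,2R,3S,4R,6S)-2-hydroxy-1-methyl-4-{1-[(trifluoromethanesulfonyl)oxy]ethenyl}-7-oxabicyclo[4.1.0]heptan-3-yl 3-methylbutanoate | C=C(OS(=O)(=O)C(F)(F)F)[C@@H]1C[C@@H]2O[C@]2(C)[C@H](O)[C@H]1OC(=O)CC(C)C | intermediate
15 | 4-methylpent-3-en-1-ol | CC(C)=CCCO | starting material
16 | 4-methylpent-3-enal | CC(C)=CCC=O | intermediate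
17 | (1R,2R,3S,4S,6S)-2-hydroxy-4-(3-hydroxy-6-methylhepta-1,5-dien-2-yl)-1-methyl-7-oxabicyclo[4.1.0]heptan-3-yl 3-methylbutanoate (C8 epimers) | C=C(C(O)CC=C(C)C)[C@@H]1C[C@@H]2O[C@]2(C)[C@H](O)[C@H]1OC(=O)CC(C)C | intermediate
18 | (1S,3S,4S,6S)-1-methyl-4-(6-methyl-3-oxohepta-1,5-dien-2-yl)-2-oxo-7-oxabicyclo[4.1.0]heptan-3-yl 3-methylbutanoate | C=C(C(=O)CC=C(C)C)[C@@H]1C[C@@H]2O[C@]2(C)C(=O)[C@H]1OC(=O)CC(C)C | intermediate
19 | (1S,3S,4S,6S)-4-[(4E)-6-hydroperoxy-6-methyl-3-oxohepta-1,4-dien-2-yl]-1-methyl-2-oxo-7-oxabicyclo[4.1.0]heptan-3-yl 3-methylbutanoate | C=C(C(=O)/C=C/C(C)(C)OO)[C@@H]1C[C@@H]2O[C@]2(C)C(=O)[C@H]1OC(=O)CC(C)C | target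

Total step count: 12. Longest linear sequence: 11 steps (steps 1 to 8 and 10 to 12); step 9 is a one-step side branch.

Steps most likely to fail

Step 1. The cycloaddition may suffer from poor regioselectivity or facial selectivity, from competing conjugate (Friedel–Crafts-type) addition of the furan to the activated acrylimide, or from loss of the endo adduct by cycloreversion. The fallback sets out from 1 and replaces catalyst control by a covalently bound auxiliary. (4S)-4-Benzyl-1,3-oxazolidin-2-one is N-acylated with acryloyl chloride to give (4S)-4-benzyl-3-(prop-2-enoyl)-1,3-oxazolidin-2-one F1. This is combined with 1 under Et2AlCl in CH2Cl2 at −78 °C; the chelate model predicts addition anti to the benzyl group. The endo diastereomers are separable by crystallisation, so the (1R,2R,4R) adduct (4S)-4-benzyl-3-{[(1R,2R,4R)-5-methyl-7-oxabicyclo[2.2.1]hept-5-en-2-yl]carbonyl}-1,3-oxazolidin-2-one F2 can be obtained pure whatever the level of induction. Transamination of F2 with Me(MeO)NH·HCl and AlMe3 comes back to the route at 4.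

Step 10. The enolisable β,γ-unsaturated aldehyde may isomerise or self-condense under the Lewis-acidic chromium conditions, or activation of the hindered enol triflate may be too slow. The fallback sets out from 14 and makes the C7–C8 bond by acylation instead of carbonyl addition. Oxidation of 14 with Dess–Martin periodinane gives the epoxy ketone (1S,3S,4R,6S)-1-methyl-2-oxo-4-{1-[(trifluoromethanesulfonyl)oxy]ethenyl}-7-oxabicyclo[4.1.0]heptan-3-yl 3-methylbutanoate F3. Stannylation with Me3SnSnMe3, Pd(PPh3)4 and LiCl gives the alkenylstannane (1S,3S,4R,6S)-1-methyl-2-oxo-4-[1-(trimethylstannyl)ethenyl]-7-oxabicyclo[4.1.0]heptan-3-yl 3-methylbutanoate F4. Stille acylation of F4 with 4-methylpent-3-enoyl chloride F5 (from 4-methylpent-3-enoic acid and oxalyl chloride) under Pd(PPh3)4 catalysis comes back to the route at 18.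

Step 12. The ene reaction may lack regioselectivity, with hydrogen abstraction from the cis methyl group giving the secondary allylic hydroperoxide, and the β,γ-unsaturated ketone may drift into conjugation before it reacts. The fallback sets out from 14 and brings in the hydroperoxide ready-made. Nozaki–Hiyama–Kishi coupling of 14 with acrolein (CrCl2, cat. NiCl2) gives (1R,2R,3S,4S,6S)-2-hydroxy-4-(3-hydroxypenta-1,4-dien-2-yl)-1-methyl-7-oxabicyclo[4.1.0]heptan-3-yl 3-methylbutanoate F6. Double Dess–Martin oxidation gives the divinyl ketone (1S,3S,4S,6S)-1-methyl-2-oxo-4-(3-oxopenta-1,4-dien-2-yl)-7-oxabicyclo[4.1.0]heptan-3-yl 3-methylbutanoate F7. Cross-metathesis of the monosubstituted vinyl ketone of F7 with 2-methylbut-3-en-2-yl hydroperoxide F8 (from 2-methylbut-3-en-2-ol, H2O2 and catalytic H2SO4), using the second-generation Hoveyda–Grubbs catalyst, should give the (E)-alkene and comes back to the route at 19.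

Further compounds
F1 | step 1 | (4S)-4-benzyl-3-(prop-2-enoyl)-1,3-oxazolidin-2-one | C=CC(=O)N1[C@@H](Cc2ccccc2)COC1=O
F2 | step 1 | (4S)-4-benzyl-3-{[(1R,2R,4R)-5-methyl-7-oxabicyclo[2.2.1]hept-5-en-2-yl]carbonyl}-1,3-oxazolidin-2-one | O=C(N3[C@@H](Cc4ccccc4)COC3=O)[C@@H]1C[C@H]2O[C@@H]1C=C2C
F3 | step 10 | (1S,3S,4R,6S)-1-methyl-2-oxo-4-{1-[(trifluoromethanesulfonyl)oxy]ethenyl}-7-oxabicyclo[4.1.0]heptan-3-yl 3-methylbutanoate | C=C(OS(=O)(=O)C(F)(F)F)[C@@H]1C[C@@H]2O[C@]2(C)C(=O)[C@H]1OC(=O)CC(C)C
F4 | step 10 | (1S,3S,4R,6S)-1-methyl-2-oxo-4-[1-(trimethylstannyl)ethenyl]-7-oxabicyclo[4.1.0]heptan-3-yl 3-methylbutanoate | C=C([Sn](C)(C)C)[C@@H]1C[C@@H]2O[C@]2(C)C(=O)[C@H]1OC(=O)CC(C)C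
F5 | step 10 | 4-methylpent-3-enoyl chloride | CC(C)=CCC(=O)Cl
F6 | step 12 | (1R,2R,3S,4S,6S)-2-hydroxy-4-(3-hydroxypenta-1,4-dien-2-yl)-1-methyl-7-oxabicyclo[4.1.0]heptan-3-yl 3-methylbutanoate | C=CC(O)C(=C)[C@@H]1C[C@@H]2O[C@]2(C)[C@H](O)[C@H]1OC(=O)CC(C)C
F7 | step 12 | (1S,3S,4S,6S)-1-methyl-2-oxo-4-(3-oxopenta-1,4-dien-2-yl)-7-oxabicyclo[4.1.0]heptan-3-yl 3-methylbutanoate | C=CC(=O)C(=C)[C@@H]1C[C@@H]2O[C@]2(C)C(=O)[C@H]1OC(=O)CC(C)C
F8 | step 12 | 2-methylbut-3-en-2-yl hydroperoxide | C=CC(C)(C)OO
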